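## Structural features

The target is an achiral, unsymmetrical diaryl ether: two benzene rings joined through one oxygen, with no stereocentre and no ring fusion. Ring A is a methyl salicylate (ester on C1, hydrogen-bonded hydroxyl on C2, methyl on C4) whose second ortho position C6 carries the ether oxygen, so the ester lies between two oxygen-bearing carbons. Ring B carries the ether oxygen on C1, a hydroxymethyl group on C2, a methoxy group on C4 and a prenyloxy group on C6, so both positions ortho to its ether oxygen are substituted. The fragile groups are the aryl prenyl ether (acid, thermal Claisen rearrangement, oxidants, hydrogenation), the benzylic alcohol, and the ring A ester, which a phenoxide on C6 of ring B could in principle attack to give a seven-membered depsidone lactone. The real difficulty is twofold: forming the crowded aryl–O–aryl bond, and telling apart the three oxygens of ring B (C1 ether, C4 methyl ether, C6 prenyl ether). The key step uses the fact that the oxygens on C4 and C6 of ring B are 1,3-related with unsubstituted C5 between them, while C1 is alpha and C2 is beta to C6. Ring B is therefore a masked 4-aryloxy-5-substituted cyclohexane-1,3-dione, and its C1 can be bonded to the ring A oxygen while it is still a non-aromatic carbon. The saturated ring B has adjacent transient stereocentres at C1, C2 and C3; all are erased on aromatisation.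

## Logic of the disconnections

18 ⇒ 16 + 17. The O–CH2 bond of the allylic ether on C6 of ring B is cut. This ether is the most acid- and heat-sensitive group, so it is put on last, after every acidic operation. The forward step must alkylate the ring B phenol of 16 selectively in the presence of the chelated ring A phenol and the primary alcohol.

16 ⇒ 14. No skeletal bond is cut; the ring A phenol and the benzylic alcohol are masked as an acetal and a silyl ether. This makes the C6 hydroxyl of ring B the only free hydroxyl at the preceding stage. Forward, both masks must fall in one operation that the benzylic alcohol and the diaryl ether survive.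

14 ⇒ 11. The C1=C2 double bond of ring B is saturated in the retrosynthetic sense, turning the phenol into a cyclohexenone that is a vinylogous methyl ester. Ring B loses its aromaticity and its 1,3-dioxygenation becomes carbonyl chemistry. Forward, a dehydrogenation across C1–C2 is required, through functionalisation of C1 alpha to the C6 ketone.

11 ⇒ 10. The O–CH3 bond at C4 is cut. The methyl ether of the target is read as the enol ether of one carbonyl of a 1,3-dione, so the C4 and C6 oxygens are differentiated before the ring is aromatic. Forward, methanol must react at C4 and not at C6.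

10 ⇒ 9. A methoxycarbonyl group is added back at C3. It is the activating group that makes the C3–C4 unit a stabilised nucleophile. Forward, it must be removed without touching the ring A ester.

9 ⇒ 6 + 7. Bonds C2–C3 and C4–C5 of ring B are cut. Ring B falls apart into an acyclic enone that already carries the ether oxygen and a three-carbon diester. Forward, conjugate addition must occur at the carbon bearing the silyloxymethyl group, and only the methyl-side enolate may acylate.

6 ⇒ 4 + 5. The C=C bond of the enone (C1=C2 in ring B numbering) is cut. An olefination fixes on which alpha-carbon of the ketone the double bond sits, which a crossed aldol of an aryloxy ketone would not guarantee. Forward, the phosphonate anion must condense with the aldehyde faster than it attacks the neighbouring ester.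

4 ⇒ 2 + 3. The bond between the ring A oxygen and the future C1 of ring B is cut. Because this bond is made to an sp3 carbon, the crowded diaryl ether never has to be formed by aryl C–O coupling. Forward, a carbenoid must be captured cleanly by a hindered, hydrogen-bonded phenol.

2 ⇒ 1. The O–CH2 bond of the acetal is cut. The two hydroxyls of 1 are equivalent, and after the first reaction the remaining one is chelated and slower, so mono-protection should be achievable.

## Other disconnections considered

Alternative 1: The cut is made in ring A, at C1–C2 and C5–C6 (C1 ester carbon, C2 hydroxyl carbon, C6 ether carbon), so ring A rather than ring B is assembled on the ether oxygen. Forward, the dienolate of anhydride A2 would add to the β-carbon of the aryloxy ynoate A3, the resulting ester enolate would acylate on an anhydride carbonyl, and decarboxylative aromatisation would give salicylate A1; one desilylation then leads to 18.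
- In its favour: the ester arrives between hydroxyl and ether with regiochemistry fixed by the polarity of both partners, and the ring A phenol is formed free, so no protecting group is needed there. The ether oxygen is again bonded to a non-aromatic carbon. The endgame is one step, which is better than the five steps after the annulation in the chosen plan.
- Against it here: A3 must be made from the fully substituted, doubly flanked phenol A4, which is itself a tetrasubstituted arene needing its own synthesis. The usual addition, halogenation and dehydrohalogenation route to aryloxy alkynoates would expose the prenyl double bond to halogen. A3 is a push–pull alkyne from which the dienolate could expel aryloxide after addition, destroying the ether.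
- Comparison: both plans are anionic Michael–acylation annulations and both avoid aryl C–O coupling, so they are equal on mechanism type. The alternative is more convergent, but it replaces a stable enone and malonate with a sensitive ynol ether. Preparing A4 and A3 is expected to cost more steps than the short endgame saves.

Alternative 2: Ring B is cut at C5–C6, C3–C4 and C1–C6. Forward, photochemical Wolff rearrangement of diazo ketone A6 in the presence of alkoxyalkyne A7 starts a cascade of (2+2) addition, four-electron ring opening and six-electron ring closure. This delivers ring B as phenol A5, which would be prenylated and desilylated to 18.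
- In its favour: ring B is formed aromatic, so no dehydrogenation is needed. The C4 methoxy group comes from A7 and the C6 hydroxyl from the ketene carbonyl, so the two oxygens are differentiated by construction. On this point the alternative is better than the chosen plan, which depends on a regioselective enol ether formation. The ether oxygen is bonded to a vinylic carbon before the ring exists, which equals the chosen plan. The endgame is two steps.
- Against it here: A6 is both a vinylogous aryl ester open to addition–elimination and a diazo compound whose preparation needs diazo transfer or acylation of a diazoalkane. A7 is volatile and unstable and must be used in excess. The photolysis competes with absorption by the benzoate chromophore. The aryl silyl ether next to the ester is base-labile, and the six-electron closure occurs at a terminus carrying the bulky aryloxy group.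
- Comparison: four pericyclic events in one flask stand against two polar bond formations. The post-annulation sequence is shorter and the overall length is at best equal, but the reagents are hazardous and scale poorly, whereas the chosen plan uses only stable intermediates.

Alternative 3: Two bonds at ring A are cut without opening a ring: the ether bond O–C6 and the bond from C1 to the carboxyl carbon. Forward, fluoride-induced elimination from silylaryl triflate A9 releases aryne A10 under an atmosphere of A11. The phenoxide of A4 adds at the aryne carbon remote from the MOM ether, and the aryl anion formed next to that ether captures A11 to give acid A8. O-methylation and removal of the MOM and silyl groups would then give 18.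
- In its favour: this is the most convergent plan. It makes both hindered bonds of ring A in one metal-free operation, with regiochemistry set by the inductive effect of the adjacent acetal oxygen. Its longest linear sequence should be shorter than the nine steps of the chosen plan, a clear advantage.
- Against it here: both partners are elaborate; A4 (with the prenyl ether in place) and A9 each need several steps. A doubly flanked phenoxide is a slow partner and is reversibly carbonated by A11. The aryl anion may be protonated before it is carboxylated, giving the ether without the carboxyl group. The MOM group must finally be removed with acid in the presence of the prenyl ether, which the chosen plan avoids.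
- Comparison: the alternative keeps both rings aromatic and needs no oxidation-state change, which is better on structure. It depends on a three-component trapping whose partitioning is hard to predict, whereas each bond of the chosen annulation forms under a thermodynamic drive. The total step count is expected to be higher although the linear sequence is shorter.

Key step: step 4

Remark on numbering: ring A is numbered C1 (ester carbon), C2 (hydroxyl), C4 (methyl), C6 (ether); ring B is numbered C1 (ether carbon), C2 (hydroxymethyl), C4 (methoxy), C6 (prenyloxy).

Remark on structure: in annulation product 9 the two ring carbonyls flank the ring CH2 and only one is next to the ester-bearing carbon, so 9 is a 3-aryloxy-2-(silyloxymethyl)-4,6-dioxocyclohexane-1-carboxylate; 2,6-dioxo locants would describe a compound that the Michael–Claisen bond set cannot produce.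

Assumption: aldehyde 5 is taken as a catalogue compound like its tert-butyldimethylsilyl analogue; the more acid-stable tert-butyldiphenylsilyl group is chosen because step 6 is acid-catalysed. The enone is made by olefination of a phosphonate, not by a crossed aldol of an aryloxyacetone, which would be ambiguous in regiochemistry.

## Route

Step 1
Reactants: 1 methyl 2,6-dihydroxy-4-methylbenzoate
Product: 2 methyl 2-hydroxy-6-(methoxymethoxy)-4-methylbenzoate
Conditions: MOMCl (1.05 equiv), iPr2NEt, CH2Cl2, 0 °C → rt
Reagents that add atoms: chloromethyl methyl ether (MOMCl), COCCl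
Why: Williamson-type O-alkylation (MOM protection); the two phenols of 1 are equivalent, and after the first alkylation the remaining hydroxyl is locked in a hydrogen bond to the ester carbonyl, so mono-protection should dominate with one equivalent of MOMCl.

Step 2
Reactants: 2 methyl 2-hydroxy-6-(methoxymethoxy)-4-methylbenzoate; 3 dimethyl (1-diazo-2-oxopropyl)phosphonate
Product: 4 dimethyl {1-[2-(methoxycarbonyl)-3-(methoxymethoxy)-5-methylphenoxy]-2-oxopropyl}phosphonate (racemic)
Conditions: Rh2(OAc)4 (1 mol %), PhMe, 80 °C, slow addition of 3
Reagents that add atoms: none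
Why: Rh2(OAc)4-catalysed carbenoid O–H insertion; with slow addition of 3 the electrophilic carbenoid should be captured by the phenol oxygen faster than it dimerises or attacks the arene, placing the future ring B carbon C1 on the ether oxygen by a bond to sp3 carbon. The new stereocentre is racemic and is destroyed in step 3.

Step 3
Reactants: 4 dimethyl {1-[2-(methoxycarbonyl)-3-(methoxymethoxy)-5-methylphenoxy]-2-oxopropyl}phosphonate; 5 (tert-butyldiphenylsilyloxy)acetaldehyde
Product: 6 methyl 2-{[(3Z)-5-(tert-butyldiphenylsilyloxy)-2-oxopent-3-en-3-yl]oxy}-6-(methoxymethoxy)-4-methylbenzoate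
Conditions: LiCl, iPr2NEt, MeCN, 0 °C → rt
Reagents that add atoms: none
Why: Horner–Wadsworth–Emmons olefination under Masamune–Roush conditions; the doubly stabilised phosphonate anion should condense with the aldehyde much faster than it attacks the hindered ring A ester, and the double bond can only form at the aryloxy-bearing carbon. The (Z)-isomer (silyloxymethyl trans to acetyl) is expected to predominate, and either geometry would serve in step 4.

Step 4
Reactants: 6 methyl 2-{[(3Z)-5-(tert-butyldiphenylsilyloxy)-2-oxopent-3-en-3-yl]oxy}-6-(methoxymethoxy)-4-methylbenzoate; 7 dimethyl malonate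
Product: 9 methyl 2-[(tert-butyldiphenylsilyloxy)methyl]-3-[2-(methoxycarbonyl)-3-(methoxymethoxy)-5-methylphenoxy]-4,6-dioxocyclohexane-1-carboxylate (racemic mixture of diastereomers; largely enolised), via malonate Michael adduct 8 (not isolated)
Conditions: NaOMe (2.2 equiv), MeOH–THF, rt → 60 °C; AcOH quench
Reagents that add atoms: none
Why: Methoxide generates the malonate anion, which should add 1,4 to the captodative enone 6 at the carbon carrying the silyloxymethyl group (ring B bond C2–C3) to give 8 after proton transfer. Equilibrating enolisation of the methyl ketone then lets the methyl carbon acylate on one of the two equivalent malonate esters (bond C4–C5) with loss of methoxide. The closest known reaction type is the Michael–Claisen (dimedone-type) annulation of enones with malonates to alkoxycarbonyl-cyclohexane-1,3-diones. Ring B closes by a 6-(enolendo)-exo-trig Claisen/Dieckmann acylation. The three new sp3 centres (C1, C2, C3) form without external control; C1 and C3 can epimerise under the conditions, so the all-equatorial isomer should prevail, but this is irrelevant because all three are erased by decarboxylation and aromatisation. The step needs chemoselectivity (1,4- over 1,2-addition, acylation on the malonate and not on the ring A ester) and regioselectivity (which alpha-carbon of the ketone closes). The soft malonate anion prefers the β-carbon; the aryloxy-bearing enolate carbon could only form a four-membered ring with the malonate or a non-enolisable benzofuranone with the di-ortho-substituted ring A ester; only the methyl-side closure ends in a stabilised dione enolate, which drives the sequence. Methoxide in methanol makes any transesterification of the methyl esters degenerate.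

Step 5
Reactants: 9 methyl 2-[(tert-butyldiphenylsilyloxy)methyl]-3-[2-(methoxycarbonyl)-3-(methoxymethoxy)-5-methylphenoxy]-4,6-dioxocyclohexane-1-carboxylate
Product: 10 methyl 2-({2-[(tert-butyldiphenylsilyloxy)methyl]-4,6-dioxocyclohexyl}oxy)-6-(methoxymethoxy)-4-methylbenzoate (racemic cis/trans mixture; largely enolised)
Conditions: LiCl, DMSO–H2O, 110–120 °C
Reagents that add atoms: none
Why: Krapcho dealkoxycarbonylation; only the β-keto ester on ring B carbon C3 can lose CO2 through an enol, whereas the hindered benzoate of ring A has no such pathway. The near-neutral conditions should spare the MOM and silyl ethers, and the C3 stereocentre disappears.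

Step 6
Reactants: 10 methyl 2-({2-[(tert-butyldiphenylsilyloxy)methyl]-4,6-dioxocyclohexyl}oxy)-6-(methoxymethoxy)-4-methylbenzoate
Product: 11 methyl 2-({2-[(tert-butyldiphenylsilyloxy)methyl]-4-methoxy-6-oxocyclohex-4-en-1-yl}oxy)-6-(methoxymethoxy)-4-methylbenzoate (racemic cis/trans mixture)
Conditions: MeOH, HC(OMe)3, CSA (5 mol %), 0 °C → rt
Reagents that add atoms: methanol, CO; trimethyl orthoformate, COC(OC)OC
Why: Acid-catalysed enol etherification of a cyclic 1,3-dione (vinylogous Fischer esterification); methanol should add to the protonated dione at C4, the carbonyl carbon remote from the bulky, electron-withdrawing aryloxy-bearing C1, and reversibility should funnel material to this less congested vinylogous ester. The tert-butyldiphenylsilyl ether and the aryl MOM ether are expected to tolerate catalytic CSA at room temperature.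

Step 7
Reactants: 11 methyl 2-({2-[(tert-butyldiphenylsilyloxy)methyl]-4-methoxy-6-oxocyclohex-4-en-1-yl}oxy)-6-(methoxymethoxy)-4-methylbenzoate
Product: 14 methyl 2-{2-[(tert-butyldiphenylsilyloxy)methyl]-6-hydroxy-4-methoxyphenoxy}-6-(methoxymethoxy)-4-methylbenzoate, via alpha-phenylselanyl ketone 12 (not isolated), via selenoxide 13 (not isolated)
Conditions: LiN(iPr)2, THF, −78 °C; PhSeCl, −78 °C; then 30% H2O2, pyridine, 0 °C → rt
Reagents that add atoms: none
Why: Kinetic alpha-prime deprotonation of the vinylogous ester at C1 and selenenylation anti to the C2 substituent, then selenoxide syn-elimination toward the C2 hydrogen, should give the keto tautomer of 14, which aromatises by proton shift. The stereocentres at C1 and C2 vanish.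

Step 8
Reactants: 14 methyl 2-{2-[(tert-butyldiphenylsilyloxy)methyl]-6-hydroxy-4-methoxyphenoxy}-6-(methoxymethoxy)-4-methylbenzoate
Product: 16 methyl 2-hydroxy-6-[2-hydroxy-6-(hydroxymethyl)-4-methoxyphenoxy]-4-methylbenzoate, via desilylated MOM ether 15 (not isolated)
Conditions: Bu4NF, THF, rt; then HCl (about 1 M), MeOH, rt
Reagents that add atoms: none
Why: Fluoride cleaves the Si–O bond and methanolic HCl then removes the aryl MOM acetal, which is activated by the ortho ester (acetal exchange). Doing this before prenylation keeps acid away from the prenyl ether, and the benzylic alcohol, which has no ortho or para alkoxy donor apart from the diaryl ether oxygen, should not ionise.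

Step 9
Reactants: 16 methyl 2-hydroxy-6-[2-hydroxy-6-(hydroxymethyl)-4-methoxyphenoxy]-4-methylbenzoate; 17 prenyl bromide (1-bromo-3-methylbut-2-ene)
Product: 18 methyl 2-hydroxy-6-{2-(hydroxymethyl)-4-methoxy-6-[(3-methylbut-2-en-1-yl)oxy]phenoxy}-4-methylbenzoate (target)
Conditions: K2CO3 (1.1 equiv), 17 (1.05 equiv), acetone, rt
Reagents that add atoms: none
Why: Williamson ether synthesis; with one equivalent of K2CO3 the free ring B phenol should be alkylated, while the ring A phenol is held in a six-membered hydrogen bond to the ester and the benzylic alcohol is not deprotonated by carbonate. Room temperature avoids Claisen rearrangement of the prenyl ether.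

## Compound list

1 | methyl 2,6-dihydroxy-4-methylbenzoate | COC(=O)c1c(O)cc(C)cc1O | starting material
2 | methyl 2-hydroxy-6-(methoxymethoxy)-4-methylbenzoate | COC(=O)c1c(O)cc(C)cc1OCOC | intermediate
3 | dimethyl (1-diazo-2-oxopropyl)phosphonate | CC(=O)C(=[N+]=[N-])P(=O)(OC)OC | starting material
4 | dimethyl {1-[2-(methoxycarbonyl)-3-(methoxymethoxy)-5-methylphenoxy]-2-oxopropyl}phosphonate (racemic) | COC(=O)c1c(OCOC)cc(C)cc1OC(C(C)=O)P(=O)(OC)OC | intermediate
5 | (tert-butyldiphenylsilyloxy)acetaldehyde | O=CCO[Si](c1ccccc1)(c1ccccc1)C(C)(C)C | starting material
6 | methyl 2-{[(3Z)-5-(tert-butyldiphenylsilyloxy)-2-oxopent-3-en-3-yl]oxy}-6-(methoxymethoxy)-4-methylbenzoate | CC(=O)/C(Oc1cc(C)cc(OCOC)c1C(=O)OC)=C/CO[Si](c1ccccc1)(c1ccccc1)C(C)(C)C | intermediate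
7 | dimethyl malonate | COC(=O)CC(=O)OC | starting material
8 | dimethyl 2-{1-(tert-butyldiphenylsilyloxy)-3-[2-(methoxycarbonyl)-3-(methoxymethoxy)-5-methylphenoxy]-4-oxopentan-2-yl}propanedioate (racemic mixture of diastereomers) | COC(=O)C(C(=O)OC)C(CO[Si](c1ccccc1)(c1ccccc1)C(C)(C)C)C(Oc1cc(C)cc(OCOC)c1C(=O)OC)C(C)=O | intermediate (not isolated)
9 | methyl 2-[(tert-butyldiphenylsilyloxy)methyl]-3-[2-(methoxycarbonyl)-3-(methoxymethoxy)-5-methylphenoxy]-4,6-dioxocyclohexane-1-carboxylate (racemic mixture of diastereomers, drawn as keto form) | COC(=O)C1C(CO[Si](c2ccccc2)(c2ccccc2)C(C)(C)C)C(Oc2cc(C)cc(OCOC)c2C(=O)OC)C(=O)CC1=O | intermediate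
10 | methyl 2-({2-[(tert-butyldiphenylsilyloxy)methyl]-4,6-dioxocyclohexyl}oxy)-6-(methoxymethoxy)-4-methylbenzoate (racemic cis/trans mixture, drawn as keto form) | COC(=O)c1c(OCOC)cc(C)cc1OC1C(CO[Si](c2ccccc2)(c2ccccc2)C(C)(C)C)CC(=O)CC1=O | intermediate
11 | methyl 2-({2-[(tert-butyldiphenylsilyloxy)methyl]-4-methoxy-6-oxocyclohex-4-en-1-yl}oxy)-6-(methoxymethoxy)-4-methylbenzoate (racemic cis/trans mixture) | COC(=O)c1c(OCOC)cc(C)cc1OC1C(CO[Si](c2ccccc2)(c2ccccc2)C(C)(C)C)CC(OC)=CC1=O | intermediate
12 | methyl 2-({2-[(tert-butyldiphenylsilyloxy)methyl]-4-methoxy-6-oxo-1-(phenylselanyl)cyclohex-4-en-1-yl}oxy)-6-(methoxymethoxy)-4-methylbenzoate (racemic, diastereomer mixture) | COC(=O)c1c(OCOC)cc(C)cc1OC1([Se]c2ccccc2)C(CO[Si](c2ccccc2)(c2ccccc2)C(C)(C)C)CC(OC)=CC1=O | intermediate (not isolated)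
13 | selenoxide of 12, methyl 2-({2-[(tert-butyldiphenylsilyloxy)methyl]-4-methoxy-6-oxo-1-(phenylseleninyl)cyclohex-4-en-1-yl}oxy)-6-(methoxymethoxy)-4-methylbenzoate (diastereomer mixture) | COC(=O)c1c(OCOC)cc(C)cc1OC1([Se](=O)c2ccccc2)C(CO[Si](c2ccccc2)(c2ccccc2)C(C)(C)C)CC(OC)=CC1=O | intermediate (not isolated)
14 | methyl 2-{2-[(tert-butyldiphenylsilyloxy)methyl]-6-hydroxy-4-methoxyphenoxy}-6-(methoxymethoxy)-4-methylbenzoate | COC(=O)c1c(OCOC)cc(C)cc1Oc1c(CO[Si](c2ccccc2)(c2ccccc2)C(C)(C)C)cc(OC)cc1O | intermediate
15 | methyl 2-[2-hydroxy-6-(hydroxymethyl)-4-methoxyphenoxy]-6-(methoxymethoxy)-4-methylbenzoate | COC(=O)c1c(OCOC)cc(C)cc1Oc1c(CO)cc(OC)cc1O | intermediate (not isolated)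
16 | methyl 2-hydroxy-6-[2-hydroxy-6-(hydroxymethyl)-4-methoxyphenoxy]-4-methylbenzoate | COC(=O)c1c(O)cc(C)cc1Oc1c(CO)cc(OC)cc1O | intermediate
17 | prenyl bromide (1-bromo-3-methylbut-2-ene) | CC(C)=CCBr | starting material
18 | methyl 2-hydroxy-6-{2-(hydroxymethyl)-4-methoxy-6-[(3-methylbut-2-en-1-yl)oxy]phenoxy}-4-methylbenzoate | COC(=O)c1c(O)cc(C)cc1Oc1c(CO)cc(OC)cc1OCC=C(C)C | target

## Step count and risk assessment

Total step count: 9. Longest linear sequence: 9 steps (1 → 18); compounds 3, 5, 7 and 17 are purchased.

Least certain steps:

Step 4 (key step). The conjugate addition may be slow because the β-carbon is deactivated by the aryloxy donor and is hindered. This would give time for base-induced double-bond migration of the γ-silyloxy enone, for loss of the silyl ether followed by lactonisation on the malonate, or for acylation of the aryloxy-bearing enolate on the ring A ester. The fallback sets out from 6 and replaces base activation of the nucleophile by Lewis acid activation of the enone. Mukaiyama–Michael addition of 1-methoxy-1-(trimethylsilyloxy)ethene (catalytic Sc(OTf)3, CH2Cl2, −78 °C, aqueous work-up) should give the δ-keto ester methyl 3-[(tert-butyldiphenylsilyloxy)methyl]-4-[2-(methoxycarbonyl)-3-(methoxymethoxy)-5-methylphenoxy]-5-oxohexanoate F1. Its intramolecular Claisen condensation (KOtBu, THF, 0 °C) forms the same C4–C5 bond and comes back to the route at 10, with no decarboxylation needed.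

Step 2. Insertion into the chelated, flanked phenol may be slow, so that the carbenoid is consumed by dimerisation or by attack on the electron-rich arene. The fallback sets out from 2 and uses no diazo compound. SN2 alkylation with chloroacetone (K2CO3, catalytic KI, acetone) should give the aryloxyacetone methyl 2-(methoxymethoxy)-4-methyl-6-(2-oxopropoxy)benzoate F2. Silylation under equilibrating conditions (TMSOTf, Et3N, CH2Cl2) should give the enol silyl ether on the aryloxy side, methyl 2-(methoxymethoxy)-4-methyl-6-{[(1Z)-2-(trimethylsilyloxy)prop-1-en-1-yl]oxy}benzoate F3. Mukaiyama aldol addition to 5 (BF3·OEt2, CH2Cl2, −78 °C) should give the β-hydroxy ketone methyl 2-{[5-(tert-butyldiphenylsilyloxy)-4-hydroxy-2-oxopentan-3-yl]oxy}-6-(methoxymethoxy)-4-methylbenzoate F4. Dehydration (MsCl, Et3N, then DBU) comes back to the route at 6. No free enolate that could acylate on the ring A ester is involved.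

Step 6. Methanol may add at the C6 carbonyl instead of C4, giving the isomeric vinylogous ester and, later, the wrong ether pattern; the acid may also begin to remove the MOM group. The fallback sets out from 10 and replaces acid-catalysed exchange by kinetic O-methylation of the dione enolate (Me2SO4, K2CO3, acetone, rt). Steric shielding and the inductive effect of the aryloxy group both direct the electrophile to the C4 oxygen, and no acid is present. It comes back at 11 and makes no new compound (F0).

Step 7. The lithium enolate at C1 may acylate intramolecularly on the ring A ester (spiro-benzofuranone formation). Selenium may also enter on the face that leaves no syn hydrogen at C2, deprotonation may occur at C3, or the product phenol may be over-oxidised by the peroxide. The fallback sets out from 11 and avoids a metal enolate. Soft enolisation (TMSOTf, Et3N, CH2Cl2, 0 °C) should give the silyl dienol ether methyl 2-({6-[(tert-butyldiphenylsilyloxy)methyl]-4-methoxy-2-(trimethylsilyloxy)cyclohexa-1,3-dien-1-yl}oxy)-6-(methoxymethoxy)-4-methylbenzoate F5. Saegusa–Ito oxidation with Pd(OAc)2 (divalent palladium) in MeCN then comes back to the route at 14. The regioisomeric dienol ether from deprotonation at C3 would converge on the same phenol.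

Step 9. Alkylation may also occur at the ring A phenol, or at carbon of the ring B phenoxide, if the hydrogen bond does not differentiate the two phenols well enough. The fallback sets out from 14, where the ring B phenol is the only free hydroxyl. Prenylation (K2CO3, 17, DMF) should give methyl 2-{2-[(tert-butyldiphenylsilyloxy)methyl]-4-methoxy-6-[(3-methylbut-2-en-1-yl)oxy]phenoxy}-6-(methoxymethoxy)-4-methylbenzoate F6. Non-protic removal of the aryl MOM group (TMSOTf, 2,2′-bipyridyl, CH2Cl2, 0 °C, then H2O) should give the silyl ether of the target, methyl 2-{2-[(tert-butyldiphenylsilyloxy)methyl]-4-methoxy-6-[(3-methylbut-2-en-1-yl)oxy]phenoxy}-6-hydroxy-4-methylbenzoate F7. Desilylation with Bu4NF in THF comes back to the route at 18.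

## Further compounds

F1 | step 4 | methyl 3-[(tert-butyldiphenylsilyloxy)methyl]-4-[2-(methoxycarbonyl)-3-(methoxymethoxy)-5-methylphenoxy]-5-oxohexanoate | COC(=O)CC(CO[Si](c1ccccc1)(c1ccccc1)C(C)(C)C)C(Oc1cc(C)cc(OCOC)c1C(=O)OC)C(C)=O
F2 | step 2 | methyl 2-(methoxymethoxy)-4-methyl-6-(2-oxopropoxy)benzoate | COC(=O)c1c(OCOC)cc(C)cc1OCC(C)=O
F3 | step 2 | methyl 2-(methoxymethoxy)-4-methyl-6-{[(1Z)-2-(trimethylsilyloxy)prop-1-en-1-yl]oxy}benzoate | COC(=O)c1c(OCOC)cc(C)cc1O/C=C(/C)O[Si](C)(C)C
F4 | step 2 | methyl 2-{[5-(tert-butyldiphenylsilyloxy)-4-hydroxy-2-oxopentan-3-yl]oxy}-6-(methoxymethoxy)-4-methylbenzoate (diastereomer mixture) | COC(=O)c1c(OCOC)cc(C)cc1OC(C(C)=O)C(O)CO[Si](c1ccccc1)(c1ccccc1)C(C)(C)C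
F0 | step 6 | none | none
F5 | step 7 | methyl 2-({6-[(tert-butyldiphenylsilyloxy)methyl]-4-methoxy-2-(trimethylsilyloxy)cyclohexa-1,3-dien-1-yl}oxy)-6-(methoxymethoxy)-4-methylbenzoate (racemic) | COC(=O)c1c(OCOC)cc(C)cc1OC1=C(O[Si](C)(C)C)C=C(OC)CC1CO[Si](c1ccccc1)(c1ccccc1)C(C)(C)C
F6 | step 9 | methyl 2-{2-[(tert-butyldiphenylsilyloxy)methyl]-4-methoxy-6-[(3-methylbut-2-en-1-yl)oxy]phenoxy}-6-(methoxymethoxy)-4-methylbenzoate | COC(=O)c1c(OCOC)cc(C)cc1Oc1c(CO[Si](c2ccccc2)(c2ccccc2)C(C)(C)C)cc(OC)cc1OCC=C(C)C
F7 | step 9 | methyl 2-{2-[(tert-butyldiphenylsilyloxy)methyl]-4-methoxy-6-[(3-methylbut-2-en-1-yl)oxy]phenoxy}-6-hydroxy-4-methylbenzoate | COC(=O)c1c(O)cc(C)cc1Oc1c(CO[Si](c2ccccc2)(c2ccccc2)C(C)(C)C)cc(OC)cc1OCC=C(C)C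
A1 | alternative 1 | methyl 2-{2-[(tert-butyldimethylsilyloxy)methyl]-4-methoxy-6-[(3-methylbut-2-en-1-yl)oxy]phenoxy}-6-hydroxy-4-methylbenzoate | COC(=O)c1c(O)cc(C)cc1Oc1c(CO[Si](C)(C)C(C)(C)C)cc(OC)cc1OCC=C(C)C
A2 | alternative 1 | 3-methylglutaconic anhydride (4-methyl-2H-pyran-2,6(3H)-dione) | CC1=CC(=O)OC(=O)C1
A3 | alternative 1 | methyl 3-{2-[(tert-butyldimethylsilyloxy)methyl]-4-methoxy-6-[(3-methylbut-2-en-1-yl)oxy]phenoxy}prop-2-ynoate | COC(=O)C#COc1c(CO[Si](C)(C)C(C)(C)C)cc(OC)cc1OCC=C(C)C
A4 | alternative 1 | 2-[(tert-butyldimethylsilyloxy)methyl]-4-methoxy-6-[(3-methylbut-2-en-1-yl)oxy]phenol | Oc1c(CO[Si](C)(C)C(C)(C)C)cc(OC)cc1OCC=C(C)C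
A5 | alternative 2 | methyl 2-(tert-butyldimethylsilyloxy)-6-{2-[(tert-butyldimethylsilyloxy)methyl]-6-hydroxy-4-methoxyphenoxy}-4-methylbenzoate | COC(=O)c1c(O[Si](C)(C)C(C)(C)C)cc(C)cc1Oc1c(CO[Si](C)(C)C(C)(C)C)cc(OC)cc1O
A6 | alternative 2 | methyl 2-(tert-butyldimethylsilyloxy)-6-({2-[(tert-butyldimethylsilyloxy)methyl]-4-diazo-3-oxobut-1-en-1-yl}oxy)-4-methylbenzoate (either alkene geometry) | COC(=O)c1c(O[Si](C)(C)C(C)(C)C)cc(C)cc1OC=C(CO[Si](C)(C)C(C)(C)C)C(=O)C=[N+]=[N-]
A7 | alternative 2 | methoxyacetylene (methoxyethyne) | COC#C
A8 | alternative 3 | 2-{2-[(tert-butyldimethylsilyloxy)methyl]-4-methoxy-6-[(3-methylbut-2-en-1-yl)oxy]phenoxy}-6-(methoxymethoxy)-4-methylbenzoic acid | OC(=O)c1c(OCOC)cc(C)cc1Oc1c(CO[Si](C)(C)C(C)(C)C)cc(OC)cc1OCC=C(C)C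
A9 | alternative 3 | 2-(methoxymethoxy)-4-methyl-6-(trimethylsilyl)phenyl trifluoromethanesulfonate | COCOc1cc(C)cc([Si](C)(C)C)c1OS(=O)(=O)C(F)(F)F
A10 | alternative 3 | 3-(methoxymethoxy)-5-methylbenzyne | COCOC1=CC(C)=CC#C1
A11 | alternative 3 | carbon dioxide | O=C=O
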